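**Plan**

1. Numbering used below: ring carbon C10 carries CH3 and vinyl; then round the ring come C5 (acrolein unit), C6 (O-angelate), C7/C8 (lactone fusion, oxygen on C8) and C9 (O-2-methylbutanoate); C11/C12 are the lactone C(=CH2) and C=O. The "methyl face" is the ring face of the C10 methyl, the "vinyl face" the other.
2. Retrosynthetic cuts, in order: both exocyclic C=CH2 groups; the O6 and O9 ester C–O bonds; the lactone (O8–C12 and C7–C11, back to a C6/C7 epoxide and a C8 phosphonoacetate); last the carbocycle at C5–C10 and C8–C9.
3. Enabling feature: C6–O and C7–C11 are trans and can come from anti opening of a C6/C7 epoxide, so the ring is a cyclohex-6-ene, a Diels–Alder adduct of diene C5=C6–C7=C8 (silyloxy on C8) and dienophile C9=C10. The C8–O/C9–O pair is electronically mismatched for a cycloaddition; a formyl group on C9 makes it matched and is later cut down to C9–O by Baeyer–Villiger oxidation.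
4. Forward order: carbocycle first (step 5); then C9–O and the C10 vinyl group (steps 6–9); then the lactone ring together with C6–O (steps 10–13); then the angelate and the acrolein unit (steps 14–17).
5. Stereochemistry: absolute configuration from a chiral oxazaborolidinium catalyst; C5, C9, C10 (and C8 provisionally) from olefin geometries and the endo rule; C9 kept by retention in the Baeyer–Villiger step; C8 inverted by Mitsunobu; C6 and C7 from hydroxyl-directed epoxidation and back-side opening; the acyl stereocentre from (R)-2-methylbutanoic acid.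

Key step: step 5

Assumption: the oxazaborolidinium catalyst is taken to expose one enal face, as its formyl C–H···O binding model predicts; the catalyst enantiomer that leads to 9 is assigned by a test reaction.

**Route**

Step 1
Reactants: 1 pent-4-en-1-ol; 2 4-methoxybenzyl chloride
Product: 3 4-methoxybenzyl pent-4-enyl ether
Conditions: NaH, n-Bu4NI (cat.), DMF, 0 °C → rt
Reagents that add atoms: none
Why: Williamson etherification of the sodium alkoxide with the benzylic chloride; no stereocentre is involved.

Step 2
Reactants: 3 4-methoxybenzyl pent-4-enyl ether; 4 (E)-but-2-enal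
Product: 5 (E)-6-(4-methoxybenzyloxy)hex-2-enal
Conditions: second-generation Grubbs catalyst (3 mol %), excess 4, CH2Cl2, 40 °C
Reagents that add atoms: none
Why: Olefin cross-metathesis of a terminal alkene with an electron-poor enal should give the (E)-enal under thermodynamic control, with propene lost.

Step 3
Reactants: 5 (E)-6-(4-methoxybenzyloxy)hex-2-enal
Product: 6 (1E,3E)-1-(tert-butyldimethylsilyloxy)-6-(4-methoxybenzyloxy)hexa-1,3-diene
Conditions: t-BuMe2SiOTf, Et3N, Et2O, 0 °C → rt
Reagents that add atoms: tert-butyldimethylsilyl trifluoromethanesulfonate, CC(C)(C)[Si](C)(C)OS(=O)(=O)C(F)(F)F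
Why: Soft vinylogous enolisation (O-silylation of the enal, then γ-deprotonation by Et3N) should give mainly the (1E,3E)-dienol silyl ether; any (3Z) isomer cannot reach the s-cis conformation and stays inert in step 5.

Step 4
Reactants: 7 methyl (E)-2-methylbut-2-enoate
Product: 8 methyl (E)-2-methyl-4-oxobut-2-enoate
Conditions: SeO2, 1,4-dioxane, reflux
Reagents that add atoms: selenium dioxide, O=[Se]=O
Why: Riley oxidation (ene reaction of SeO2 at the α-carbon of the enoate, then [2,3]-sigmatropic shift) should oxidise the γ-methyl group to the aldehyde with the (E) geometry kept.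

Step 5
Reactants: 6 (1E,3E)-1-(tert-butyldimethylsilyloxy)-6-(4-methoxybenzyloxy)hexa-1,3-diene; 8 methyl (E)-2-methyl-4-oxobut-2-enoate
Product: 9 methyl 5-(tert-butyldimethylsilyloxy)-6-formyl-2-[2-(4-methoxybenzyloxy)ethyl]-1-methylcyclohex-3-ene-1-carboxylate (ring C1 = C10, C2 = C5, C3=C4 = C6=C7, C5 = C8, C6 = C9); C10–CH3, C5 chain, C8–OSi and C9–CHO all on the methyl face, CO2CH3 on the other
Conditions: 3,3-diphenyl-1-(2-methylphenyl)tetrahydro-1H,3H-pyrrolo[1,2-c][1,3,2]oxazaborole·(CF3SO2)2NH (15 mol %, the enantiomer that delivers 9), CH2Cl2, −78 → −40 °C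
Reagents that add atoms: none
Why: Normal-electron-demand Diels–Alder reaction: the enal, bound through its formyl oxygen to the cationic boron, adds to the 1-silyloxydiene in a concerted, asynchronous [4π+2π] event; the closest known type is the oxazaborolidinium-catalysed cycloaddition of silyloxydienes to 2-enals. The one ring that closes is the carbocycle C5–C6–C7–C8–C9–C10, by intermolecular suprafacial [4+2] closure that forms C5–C10 and C8–C9 and leaves the C6=C7 alkene. Regiochemistry follows from polarity: the silyloxy donor makes C5 the nucleophilic diene terminus and it bonds to C10, the β-carbon of the activated formyl group, so the oxygen-bearing C8 ends next to the formyl-bearing C9; the ester on C10, which the catalyst does not bind, cannot reverse this. C5 and C8 are cis because both diene double bonds are E, formyl and methyl are cis because the dienophile is E, and the endo position of the boron-bound formyl group puts C9–CHO and C10–CH3 on the face of the C5 chain and the C8 silyloxy group, the ester on the other face. The absolute configuration is controlled by the catalyst, whose aryl groups cover one face of the s-trans enal. The step needs regio-, endo- and face selectivity and must outrun vinylogous Mukaiyama addition to the formyl carbon; activation of the aldehyde alone, the low temperature and the second (ester) acceptor on the dienophile double bond are what should secure them.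

Step 6
Reactants: 9 Diels–Alder adduct
Product: 10 formate: as 9 with C9–OCHO in place of C9–CHO, oxygen on the methyl face
Conditions: mCPBA, CH2Cl2, 0 °C
Reagents that add atoms: 3-chloroperoxybenzoic acid, O=C(OO)c1cccc(Cl)c1
Why: Baeyer–Villiger oxidation of the α-branched aldehyde: the secondary ring carbon C9 migrates to oxygen with retention, so C9–O appears on the methyl face; the aldehyde should react faster than the hindered ring alkene, flanked by the silyloxy group and the branched C5, is epoxidised.

Step 7
Reactants: 10 formate
Product: 11 hydroxy aldehyde: 5-(tert-butyldimethylsilyloxy)-6-hydroxy-2-[2-(4-methoxybenzyloxy)ethyl]-1-methylcyclohex-3-ene-1-carbaldehyde; CH3, chain, OSi and OH all on the methyl face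
Conditions: i-Bu2AlH (3.2 equiv), CH2Cl2, −78 °C; aq. potassium sodium tartrate
Reagents that add atoms: none
Why: Hydride cleaves the formate and half-reduces the neopentyl methyl ester; the aluminium hemiacetal, chelated to the neighbouring C9 aluminium alkoxide and shielded by the quaternary carbon, should persist at −78 °C and release the aldehyde only on hydrolytic work-up.

Step 8
Reactants: 11 hydroxy aldehyde; 12 (R)-2-methylbutanoic acid
Product: 13 C9 (R)-2-methylbutanoate of 11
Conditions: DCC, DMAP (cat.), CH2Cl2, 0 °C → rt
Reagents that add atoms: none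
Why: Steglich esterification (carbodiimide activation, acyl transfer by DMAP) of the hindered C9 hydroxyl; no new stereocentre is formed and the α-centre of the acid should not be enolised under these conditions.

Step 9
Reactants: 13 ester aldehyde
Product: 14 vinyl compound: as 13 with C10–CH=CH2 in place of C10–CHO
Conditions: Ph3PCH3Br, KN(SiMe3)2, THF, −78 → 0 °C
Reagents that add atoms: methyltriphenylphosphonium bromide, C[P+](c1ccccc1)(c1ccccc1)c1ccccc1.[Br-]
Why: Wittig methylenation of the non-enolisable aldehyde on the quaternary carbon gives the C10 vinyl group; the ylide at low temperature should leave the ester alone.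

Step 10
Reactants: 14 vinyl compound
Product: 15 allylic alcohol: as 14 with free C8–OH on the methyl face
Conditions: HF·pyridine, THF, 0 °C → rt
Reagents that add atoms: none
Why: Fluoride cleavage of the secondary silyl ether under acidic conditions, which avoid base-promoted migration of the neighbouring cis acyl group.

Step 11
Reactants: 15 allylic alcohol
Product: 16 epoxy alcohol: C6–C7 epoxide of 15 with the epoxide oxygen on the methyl face, cis to C8–OH
Conditions: VO(acac)2 (5 mol %), t-BuOOH, CH2Cl2, 0 °C → rt
Reagents that add atoms: tert-butyl hydroperoxide, CC(C)(C)OO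
Why: Hydroxyl-directed epoxidation of the allylic alcohol by the vanadium alkylperoxide places the oxygen on the face of the C8 hydroxyl; the isolated vinyl group has no directing group and should be left.

Step 12
Reactants: 16 epoxy alcohol; 17 (diethoxyphosphoryl)acetic acid
Product: 18 C8 (diethoxyphosphoryl)acetate with inverted C8 (ester oxygen on the vinyl face), epoxide as in 16
Conditions: PPh3, DIAD, THF, 0 °C → rt
Reagents that add atoms: none
Why: Mitsunobu esterification: the carboxylate displaces the oxyphosphonium group with inversion, moving the C8 oxygen to the vinyl face; the cis epoxide and cis acyloxy neighbours cannot take part by back-side attack.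

Step 13
Reactants: 18 epoxy phosphonoacetate
Product: 20 α-methylene lactone alcohol (cis-fused lactone on the vinyl face at C7/C8; C6–OH on the methyl face), via phosphono lactone 19 (not isolated)
Conditions: NaH, THF, 0 °C → rt; then (CH2O)n, rt
Reagents that add atoms: formaldehyde (from paraformaldehyde), C=O
Why: The phosphonate-stabilised carbanion opens the epoxide at C7 (5-exo-tet, back-side, trans-diaxial), which sets C7–C11 cis to the C8 oxygen and leaves C6–O on the methyl face; after proton transfer the α-phosphono lactone anion undergoes Horner–Wadsworth–Emmons olefination with formaldehyde to the exocyclic methylene.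

Step 14
Reactants: 20 α-methylene lactone alcohol; 21 (Z)-2-methylbut-2-enoic acid (angelic acid)
Product: 22 C6 angelate of 20
Conditions: 2,4,6-Cl3C6H2COCl, Et3N, toluene, rt; then 20, 80 °C
Reagents that add atoms: none
Why: Yamaguchi-type esterification through the 2,4,6-trichlorobenzoyl mixed anhydride acylates the hindered axial C6 hydroxyl; thermal acyl transfer without a nucleophilic catalyst should keep the (Z) geometry.

Step 15
Reactants: 22 angelate
Product: 23 primary alcohol: as 22 with C5–CH2CH2OH
Conditions: DDQ, CH2Cl2/H2O, 0 °C → rt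
Reagents that add atoms: none
Why: Oxidative cleavage of the electron-rich 4-methoxybenzyl ether (hydride abstraction, hydrolysis of the oxocarbenium ion) should leave esters, lactone and alkenes untouched.

Step 16
Reactants: 23 primary alcohol
Product: 24 aldehyde: as 22 with C5–CH2CHO
Conditions: Dess–Martin periodinane, CH2Cl2, 0 °C → rt
Reagents that add atoms: none
Why: Dess–Martin oxidation of the primary alcohol to the aldehyde under neutral conditions; no stereocentre is affected.

Step 17
Reactants: 24 aldehyde
Product: 26 target CNP0295282.1, via Mannich base 25 (not isolated)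
Conditions: CH2=NMe2+ I−, Et3N (cat.), CH2Cl2, rt → 40 °C
Reagents that add atoms: N,N-dimethylmethyleneiminium iodide (Eschenmoser's salt), C=[N+](C)C.[I-]
Why: Mannich reaction of the aldehyde enol with the iminium salt and E1cB loss of dimethylamine (Eschenmoser α-methylenation) gives the 2-substituted acrolein; the amine is held as its hydroiodide and so should not add to the α-methylene lactone.

**Compound list**

1 | pent-4-en-1-ol | C=CCCCO | starting material
2 | 4-methoxybenzyl chloride | COc1ccc(CCl)cc1 | starting material
3 | 4-methoxybenzyl pent-4-enyl ether | C=CCCCOCc1ccc(OC)cc1 | intermediate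
4 | (E)-but-2-enal | C/C=C/C=O | starting material
5 | (E)-6-(4-methoxybenzyloxy)hex-2-enal | O=C/C=C/CCCOCc1ccc(OC)cc1 | intermediate
6 | (1E,3E)-1-(tert-butyldimethylsilyloxy)-6-(4-methoxybenzyloxy)hexa-1,3-diene | CC(C)(C)[Si](C)(C)O/C=C/C=C/CCOCc1ccc(OC)cc1 | intermediate
7 | methyl (E)-2-methylbut-2-enoate (methyl tiglate) | C/C=C(\C)C(=O)OC | starting material
8 | methyl (E)-2-methyl-4-oxobut-2-enoate | O=C/C=C(\C)C(=O)OC | intermediate
9 | methyl 5-(tert-butyldimethylsilyloxy)-6-formyl-2-[2-(4-methoxybenzyloxy)ethyl]-1-methylcyclohex-3-ene-1-carboxylate; CH3, chain, OSi and CHO all cis, CO2CH3 trans to them | COC(=O)[C@@]1(C)[C@H](CCOCc2ccc(OC)cc2)C=C[C@H](O[Si](C)(C)C(C)(C)C)[C@@H]1C=O | intermediate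
10 | formate: 9 with OCHO in place of CHO on C9, same configuration | COC(=O)[C@@]1(C)[C@H](CCOCc2ccc(OC)cc2)C=C[C@H](O[Si](C)(C)C(C)(C)C)[C@@H]1OC=O | intermediate
11 | 5-(tert-butyldimethylsilyloxy)-6-hydroxy-2-[2-(4-methoxybenzyloxy)ethyl]-1-methylcyclohex-3-ene-1-carbaldehyde; CH3, chain, OSi and OH all cis | O=C[C@@]1(C)[C@H](CCOCc2ccc(OC)cc2)C=C[C@H](O[Si](C)(C)C(C)(C)C)[C@@H]1O | intermediate
12 | (R)-2-methylbutanoic acid | CC[C@@H](C)C(=O)O | starting material
13 | C9 (R)-2-methylbutanoate of 11 | O=C[C@@]1(C)[C@H](CCOCc2ccc(OC)cc2)C=C[C@H](O[Si](C)(C)C(C)(C)C)[C@@H]1OC(=O)[C@H](C)CC | intermediate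
14 | vinyl compound: 13 with C10–CH=CH2 in place of C10–CHO | C=C[C@@]1(C)[C@H](CCOCc2ccc(OC)cc2)C=C[C@H](O[Si](C)(C)C(C)(C)C)[C@@H]1OC(=O)[C@H](C)CC | intermediate
15 | allylic alcohol: 14 with free C8–OH on the methyl face | C=C[C@@]1(C)[C@H](CCOCc2ccc(OC)cc2)C=C[C@H](O)[C@@H]1OC(=O)[C@H](C)CC | intermediate
16 | epoxy alcohol: C6–C7 epoxide of 15, epoxide oxygen cis to C8–OH (methyl face) | C=C[C@@]1(C)[C@H](CCOCc2ccc(OC)cc2)[C@@H]3O[C@@H]3[C@H](O)[C@@H]1OC(=O)[C@H](C)CC | intermediate
17 | (diethoxyphosphoryl)acetic acid | CCOP(=O)(CC(=O)O)OCC | starting material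
18 | C8 (diethoxyphosphoryl)acetate of 16 with inverted C8 (ester oxygen on the vinyl face) | C=C[C@@]1(C)[C@H](CCOCc2ccc(OC)cc2)[C@@H]3O[C@@H]3[C@@H](OC(=O)CP(=O)(OCC)OCC)[C@@H]1OC(=O)[C@H](C)CC | intermediate
19 | α-(diethoxyphosphoryl) γ-lactone (formed as its sodium salt, C11 epimers): lactone cis-fused on the vinyl face at C7/C8, C6–OH on the methyl face | C=C[C@@]1(C)[C@H](CCOCc3ccc(OC)cc3)[C@H](O)[C@H]2C(P(=O)(OCC)OCC)C(=O)O[C@H]2[C@@H]1OC(=O)[C@H](C)CC | intermediate (not isolated)
20 | α-methylene lactone alcohol: 19 with C11=CH2 in place of the phosphoryl group | C=C[C@@]1(C)[C@H](CCOCc3ccc(OC)cc3)[C@H](O)[C@H]2C(=C)C(=O)O[C@H]2[C@@H]1OC(=O)[C@H](C)CC | intermediate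
21 | (Z)-2-methylbut-2-enoic acid (angelic acid) | C/C=C(/C)C(=O)O | starting material
22 | C6 angelate of 20 | C=C[C@@]1(C)[C@H](CCOCc3ccc(OC)cc3)[C@H](OC(=O)/C(C)=C\C)[C@H]2C(=C)C(=O)O[C@H]2[C@@H]1OC(=O)[C@H](C)CC | intermediate
23 | primary alcohol: 22 with C5–CH2CH2OH | C=C[C@@]1(C)[C@H](CCO)[C@H](OC(=O)/C(C)=C\C)[C@H]2C(=C)C(=O)O[C@H]2[C@@H]1OC(=O)[C@H](C)CC | intermediate
24 | aldehyde: 22 with C5–CH2CHO | C=C[C@@]1(C)[C@H](CC=O)[C@H](OC(=O)/C(C)=C\C)[C@H]2C(=C)C(=O)O[C@H]2[C@@H]1OC(=O)[C@H](C)CC | intermediate
25 | Mannich base (formed as its hydroiodide): 24 with CH2N(CH3)2 on the aldehyde α-carbon | C=C[C@@]1(C)[C@H](C(CN(C)C)C=O)[C@H](OC(=O)/C(C)=C\C)[C@H]2C(=C)C(=O)O[C@H]2[C@@H]1OC(=O)[C@H](C)CC | intermediate (not isolated)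
26 | CNP0295282.1 | C=C[C@@]1(C)[C@H](C(=C)C=O)[C@H](OC(=O)/C(C)=C\C)[C@H]2C(=C)C(=O)O[C@H]2[C@@H]1OC(=O)[C@H](C)CC | target

**Count and risks**

Total steps: 17. Longest linear sequence: 16 (steps 1–3 and 5–17).

Step 6. What may go wrong: hydride migration in place of carbon migration (over-oxidation to the carboxylic acid), epoxidation of the ring alkene, or loss of silanol from the β-silyloxy aldehyde. The fallback sets out from 6 and comes back at 11. A Wittig reaction of methylglyoxal with methyl 2-(triphenylphosphoranylidene)propanoate gives methyl (E)-2-methyl-4-oxopent-2-enoate F5. Cycloaddition of 6 with it under the conditions of step 5, with catalyst of the handedness required for this enone, gives the methyl ketone adduct F6. Baeyer–Villiger oxidation with Me3SiOOSiMe3 and SnCl4, a reagent that spares alkenes and in which the secondary carbon migrates in preference to methyl, gives the C9 acetate F7. i-Bu2AlH as in step 7 then cleaves the acetate and half-reduces the ester to give 11.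

Step 5. What may go wrong: poor face discrimination by the catalyst, or vinylogous Mukaiyama addition of the diene to the formyl carbon under the cationic Lewis acid. The fallback sets out from 6 and 8 and comes back at 13. Thermal cycloaddition without catalyst (toluene, 80 °C) gives racemic endo adduct, that is 9 together with its enantiomer F1. The mixture is taken through steps 6 and 7, so that the enantiomeric formate F2 and the enantiomeric hydroxy aldehyde F3 accompany 10 and 11. Steglich esterification with 12 then gives 13 and its diastereomer F4, which are separated by chromatography (resolution through the chiral acid).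

Step 13. What may go wrong: slow opening of the epoxide by the stabilised carbanion, so that acyl transfer or decomposition of the sodium salt competes. The fallback sets out from 16 and comes back at 20. Mitsunobu reaction of 16 with propiolic acid (PPh3, DIAD) gives the inverted C8 propiolate F8. Trivalent titanium (Cp2TiCl, from Cp2TiCl2 and Zn, THF) opens the epoxide homolytically; the C7 radical adds 5-exo-dig to the alkyne and the vinyl radical is reduced, which gives 20 directly.

**Further compounds**

F1 | step 5 | enantiomer of 9 | COC(=O)[C@]1(C)[C@@H](CCOCc2ccc(OC)cc2)C=C[C@@H](O[Si](C)(C)C(C)(C)C)[C@H]1C=O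
F2 | step 5 | enantiomer of 10 | COC(=O)[C@]1(C)[C@@H](CCOCc2ccc(OC)cc2)C=C[C@@H](O[Si](C)(C)C(C)(C)C)[C@H]1OC=O
F3 | step 5 | enantiomer of 11 | O=C[C@]1(C)[C@@H](CCOCc2ccc(OC)cc2)C=C[C@@H](O[Si](C)(C)C(C)(C)C)[C@H]1O
F4 | step 5 | diastereomer of 13 (all ring stereocentres inverted, acyl group (R)) | O=C[C@]1(C)[C@@H](CCOCc2ccc(OC)cc2)C=C[C@@H](O[Si](C)(C)C(C)(C)C)[C@H]1OC(=O)[C@H](C)CC
F5 | step 6 | methyl (E)-2-methyl-4-oxopent-2-enoate | CC(=O)/C=C(\C)C(=O)OC
F6 | step 6 | methyl ketone adduct: 9 with C9–C(=O)CH3 in place of C9–CHO | COC(=O)[C@@]1(C)[C@H](CCOCc2ccc(OC)cc2)C=C[C@H](O[Si](C)(C)C(C)(C)C)[C@@H]1C(C)=O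
F7 | step 6 | C9 acetate: 10 with OC(=O)CH3 in place of OCHO | COC(=O)[C@@]1(C)[C@H](CCOCc2ccc(OC)cc2)C=C[C@H](O[Si](C)(C)C(C)(C)C)[C@@H]1OC(C)=O
F8 | step 13 | C8 propiolate of the epoxide with inverted C8 (18 with a propynoyl in place of the phosphonoacetyl group) | C=C[C@@]1(C)[C@H](CCOCc2ccc(OC)cc2)[C@@H]3O[C@@H]3[C@@H](OC(=O)C#C)[C@@H]1OC(=O)[C@H](C)CC
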